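The furofuran is cut back to ring A (C7–O–C9'–C8'–C8). Its O–C9'–C8' segment, with C7' branching from C8', is the carbon chain of butadiene monoxide. C7–C8, with C9 on C8, is the alkene of an arylidene malonate. One palladium-catalysed dynamic kinetic asymmetric (3+2) annulation of the racemic epoxide forms C7–O and C8–C8', closes ring A and sets C7 and C8' cis. The acceptor is the dimethyl malonate condensate of O-tosylvanillin. The sulfonate, preferred to a silyl ether, activates the alkene, survives dealkoxycarbonylation and later blocks ionisation at C7. The geminal diester leaves C8 open until lactonisation onto C7'–OH fixes it.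

Key step: step 3

Atom labels: C7, C8 and C9 are the ArCH, the ring-fusion CH and the OCH2 of the half that ends as the free phenol. Primed labels belong to the prenyloxyaryl half. Ring B is C7'–O–C9–C8–C8'. The target is (7R,8R,7'S,8'R): cis-fused, guaiacyl group endo, prenyloxyaryl group exo.

Assumption: the (R,R)-ligand is taken to give (R) at C8', by analogy with the face on which imide and alcohol nucleophiles attack the internal terminus of this same allyl complex; if the antipode forms, the (S,S)-ligand is used and nothing else changes.

Remark: C7' is carried as both epimers in 13 to 16, so it is left undefined in their SMILES; step 9 sets it.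

Step 1
Reactants: 1 vanillin
Product: 2 4-formyl-2-methoxyphenyl 4-methylbenzenesulfonate (O-tosylvanillin)
Conditions: TsCl, K2CO3, acetone, reflux
Reagents that add atoms: 4-toluenesulfonyl chloride, Cc1ccc(cc1)S(=O)(=O)Cl
Why: O-Sulfonylation of the phenoxide is a standard phenol protection, the aldehyde is inert to K2CO3 and the sulfonyl chloride, and no stereocentre is involved.

Step 2
Reactants: 2 O-tosylvanillin; 3 dimethyl malonate
Product: 4 dimethyl 2-[(3-methoxy-4-tosyloxyphenyl)methylidene]malonate
Conditions: piperidine (10 mol %), AcOH (20 mol %), toluene, reflux, Dean–Stark trap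
Reagents that add atoms: none
Why: Knoevenagel condensation under piperidinium acetate catalysis with azeotropic removal of water is reliable for aromatic aldehydes, the electron-poor tosyloxy ring speeds it, and the two equal esters leave no alkene geometry to control.

Step 3
Reactants: 4 dimethyl 2-[(3-methoxy-4-tosyloxyphenyl)methylidene]malonate; 5 butadiene monoxide (racemic)
Product: 6 dimethyl (2S,4R)-2-(3-methoxy-4-tosyloxyphenyl)-4-vinyltetrahydrofuran-3,3-dicarboxylate (ring A; 2,4-cis; C2 = C7, C3 = C8, C4 = C8', C5 = C9', vinyl CH = C7')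
Conditions: Pd2(dba)3·CHCl3 (2.5 mol %), (1R,2R)-N,N'-bis[2-(diphenylphosphino)benzoyl]cyclohexane-1,2-diamine (7.5 mol %), 5 (1.5 equiv, slow addition), CH2Cl2, 0 °C → rt
Reagents that add atoms: none
Why: Zerovalent palladium opens either enantiomer of 5 at the allylic C–O bond to a π-allyl complex carrying a CH2O(−) arm, the two diastereomeric ligand–allyl complexes interconvert by π-σ-π exchange through the unsubstituted terminus faster than they are consumed, the alkoxide adds to C7 of 4 (oxa-Michael), and the resulting malonate carbanion C8 alkylates the internal allyl carbon C8' anti to the metal. The closest known chemistry is the palladium-catalysed (3+2) annulation of vinyl epoxides with doubly activated alkenes, combined with the dynamic kinetic asymmetric allylic substitution of butadiene monoxide under this ligand family. Ring A closes in a 5-exo-trig sense (the remaining C=C stays outside the ring), which the three-atom O–C7–C8 tether favours over 7-endo attack at the allyl CH2, so the branched regiochemistry is secured by the substrate. C8' (R) is controlled by the chiral pocket of the ligand, which lets only one of the equilibrating allyl complexes reach the C–C bond-forming transition state. C7 (S) is controlled relative to C8': alkoxide addition to a malonate acceptor is reversible, so both C7 epimers of the carbanion drain through the lower envelope transition state with aryl and vinyl groups pseudo-equatorial, that is 2,4-cis. The step needs chemo-, regio-, diastereo- and enantioselectivity, and the substrate contributes the electron-poor tosyloxyaryl group (capture of the alkoxide faster than epoxide oligomerisation) and two identical esters (no third stereocentre to control).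

Step 4
Reactants: 6 dimethyl (2S,4R)-2-(3-methoxy-4-tosyloxyphenyl)-4-vinyltetrahydrofuran-3,3-dicarboxylate
Product: 8 dimethyl (2S,4R)-4-formyl-2-(3-methoxy-4-tosyloxyphenyl)tetrahydrofuran-3,3-dicarboxylate, via secondary ozonide 7 (not isolated)
Conditions: O3, CH2Cl2, −78 °C; then Me2S, −78 °C → rt
Reagents that add atoms: ozone, [O-][O+]=O
Why: Ozonolysis by the Criegee mechanism cleaves the only alkene present while the sulfonate-deactivated arene is spared, and the neutral Me2S reduction avoids enolisation of the new aldehyde, so C7 and C8' are untouched.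

Step 5
Reactants: 9 4-bromo-2-methoxyphenol; 10 prenyl bromide (1-bromo-3-methylbut-2-ene)
Product: 11 4-bromo-2-methoxy-1-(3-methylbut-2-enyloxy)benzene
Conditions: K2CO3, acetone, reflux
Reagents that add atoms: none
Why: Williamson ether synthesis, an SN2 displacement of the primary allylic bromide by the phenoxide, proceeds without allylic transposition under these mild conditions.

Step 6
Reactants: 8 dimethyl (2S,4R)-4-formyl-2-(3-methoxy-4-tosyloxyphenyl)tetrahydrofuran-3,3-dicarboxylate; 11 4-bromo-2-methoxy-1-(3-methylbut-2-enyloxy)benzene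
Product: 14 lactone ester (7S,8S,8'R; cis-fused ring A/γ-lactone bicycle bearing CO2Me on C8; both C7' epimers), via arylmagnesium bromide 12 (not isolated), via hydroxy diester 13 (not isolated)
Conditions: 11, Mg, LiCl, THF, rt; then 8, THF, −78 °C; aq NH4Cl; crude, DBU (10 mol %), CH2Cl2, rt
Reagents that add atoms: none
Why: Grignard addition to the aldehyde at −78 °C outruns attack on the hindered esters and the aryl sulfonate, and base-catalysed lactonisation (5-exo-trig acyl substitution) can only engage the ester on the same face of ring A as the C7' side chain, which thereby becomes C9; both C7' epimers are accepted because step 9 erases that centre.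

Step 7
Reactants: 14 lactone ester
Product: 15 lactone (7R,8S,8'R)-3,3'-dimethoxy-4'-(3-methylbut-2-enyloxy)-4-tosyloxy-7,9':7',9-diepoxylignan-9-one (both C7' epimers)
Conditions: LiCl (3 equiv), H2O (3 equiv), DMSO, 140 °C
Reagents that add atoms: none
Why: Krapcho dealkoxycarbonylation (SN2 demethylation by chloride, loss of CO2, protonation of the lactone enolate) sets C8, because a γ-lactone fused to ring A can only be cis-fused, so the proton arrives on the face of H8' and aryl, C9 and C7' end all-cis on ring A; the sulfonate tolerates hot wet DMSO where an aryl silyl ether would not.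

Step 8
Reactants: 15 lactone
Product: 16 4-[(2R,3R,4R)-4-{hydroxy[3-methoxy-4-(3-methylbut-2-enyloxy)phenyl]methyl}-3-(hydroxymethyl)tetrahydrofuran-2-yl]-2-methoxyphenyl 4-methylbenzenesulfonate (diol; both C7' epimers)
Conditions: LiBH4, THF, 0 °C → rt
Reagents that add atoms: none
Why: Hydride reduction of the lactone to the 1,4-diol with LiBH4 touches no stereocentre and leaves the aryl sulfonate, the aryl ethers and the trisubstituted alkene alone.

Step 9
Reactants: 16 diol
Product: 17 4-[(1R,3aR,4S,6aR)-4-[3-methoxy-4-(3-methylbut-2-enyloxy)phenyl]tetrahydro-1H,3H-furo[3,4-c]furan-1-yl]-2-methoxyphenyl 4-methylbenzenesulfonate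
Conditions: camphor-10-sulfonic acid (5 mol %), 4 Å MS, CH2Cl2, −20 → 0 °C; Et3N quench
Reagents that add atoms: none
Why: Acid-catalysed dehydrative cycloetherification of SN1 type: both C7' carbinols ionise to one 4-alkoxybenzyl cation, which the C9 hydroxyl captures 5-exo-trig on the face that puts the aryl group anti to C9' (exo, 7'S), an outcome favoured kinetically and also thermodynamically since the endo,endo bicycle is the most crowded, while the tosyloxy ring keeps C7 from ionising and catalytic acid at low temperature spares the prenyl ether.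

Step 10
Reactants: 17 O-tosyl furofuran
Product: 18 4-[(1R,3aR,4S,6aR)-4-[3-methoxy-4-(3-methylbut-2-enyloxy)phenyl]tetrahydro-1H,3H-furo[3,4-c]furan-1-yl]-2-methoxyphenol (target)
Conditions: KOH, EtOH–THF–H2O, 70 °C; aq NH4Cl
Reagents that add atoms: none
Why: Alkaline hydrolysis of the aryl sulfonate by attack of hydroxide at sulfur frees the phenol, and the ethers, the alkene and all four stereocentres are inert to base at this temperature.

Compound list
1 | vanillin | COc1cc(C=O)ccc1O | starting material
2 | 4-formyl-2-methoxyphenyl 4-methylbenzenesulfonate | COc1cc(C=O)ccc1OS(=O)(=O)c1ccc(C)cc1 | intermediate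
3 | dimethyl malonate | COC(=O)CC(=O)OC | starting material
4 | dimethyl 2-[(3-methoxy-4-tosyloxyphenyl)methylidene]malonate | COC(=O)C(=Cc1ccc(OS(=O)(=O)c2ccc(C)cc2)c(OC)c1)C(=O)OC | intermediate
5 | butadiene monoxide (2-vinyloxirane), racemic | C=CC1CO1 | starting material
6 | dimethyl (2S,4R)-2-(3-methoxy-4-tosyloxyphenyl)-4-vinyltetrahydrofuran-3,3-dicarboxylate | COc1cc([C@@H]2OC[C@H](C=C)C2(C(=O)OC)C(=O)OC)ccc1OS(=O)(=O)c1ccc(C)cc1 | intermediate
7 | secondary ozonide of 6 (1,2,4-trioxolan-3-yl on C8', acetal carbon as a mixture) | COc1cc([C@@H]2OC[C@H](C3OCOO3)C2(C(=O)OC)C(=O)OC)ccc1OS(=O)(=O)c1ccc(C)cc1 | intermediate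
8 | dimethyl (2S,4R)-4-formyl-2-(3-methoxy-4-tosyloxyphenyl)tetrahydrofuran-3,3-dicarboxylate | COc1cc([C@@H]2OC[C@H](C=O)C2(C(=O)OC)C(=O)OC)ccc1OS(=O)(=O)c1ccc(C)cc1 | intermediate
9 | 4-bromo-2-methoxyphenol | COc1cc(Br)ccc1O | starting material
10 | prenyl bromide | CC(C)=CCBr | starting material
11 | 4-bromo-2-methoxy-1-(3-methylbut-2-enyloxy)benzene | COc1cc(Br)ccc1OCC=C(C)C | intermediate
12 | [3-methoxy-4-(3-methylbut-2-enyloxy)phenyl]magnesium bromide | COc1cc([Mg]Br)ccc1OCC=C(C)C | intermediate
13 | dimethyl (2S,4R)-4-{hydroxy[3-methoxy-4-(3-methylbut-2-enyloxy)phenyl]methyl}-2-(3-methoxy-4-tosyloxyphenyl)tetrahydrofuran-3,3-dicarboxylate (C7' epimers) | COc1cc([C@@H]2OC[C@H](C(O)c3ccc(OCC=C(C)C)c(OC)c3)C2(C(=O)OC)C(=O)OC)ccc1OS(=O)(=O)c1ccc(C)cc1 | intermediate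
14 | lactone ester, (7S,8S,8'R), CO2Me on C8 on the convex face, C7' epimers | COc1cc([C@@H]2OC[C@H]3[C@]2(C(=O)OC)C(=O)OC3c2ccc(OCC=C(C)C)c(OC)c2)ccc1OS(=O)(=O)c1ccc(C)cc1 | intermediate
15 | lactone, (7R,8S,8'R), cis-fused, C7' epimers | COc1cc([C@@H]2OC[C@H]3[C@@H]2C(=O)OC3c2ccc(OCC=C(C)C)c(OC)c2)ccc1OS(=O)(=O)c1ccc(C)cc1 | intermediate
16 | diol, (7R,8R,8'R), all-cis ring A, C7' epimers | COc1cc([C@@H]2OC[C@H](C(O)c3ccc(OCC=C(C)C)c(OC)c3)[C@@H]2CO)ccc1OS(=O)(=O)c1ccc(C)cc1 | intermediate
17 | O-tosyl furofuran, (7R,8R,7'S,8'R) | COc1cc([C@@H]2OC[C@H]3[C@@H]2CO[C@@H]3c2ccc(OCC=C(C)C)c(OC)c2)ccc1OS(=O)(=O)c1ccc(C)cc1 | intermediate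
18 | target, (7R,8R,7'S,8'R) | COc1cc([C@@H]2OC[C@H]3[C@@H]2CO[C@@H]3c2ccc(OCC=C(C)C)c(OC)c2)ccc1O | target

Total step count: 10. Longest linear sequence: 9 (steps 1–4 and 6–10; step 5 is the side branch).

Steps most likely to fail

1. Step 3. Capture of the alkoxide by the diester acceptor may be slow, so that oligomerisation or isomerisation of the epoxide takes over. The cis selectivity of the ring closure may also be insufficient. The fallback changes the acceptor, not the catalyst.
- Setting out from 2, Knoevenagel condensation with Meldrum's acid (2,2-dimethyl-1,3-dioxane-4,6-dione) gives the arylidene Meldrum's acid F1. This is a much stronger electrophile, of the class for which this annulation is documented.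
- Annulation of F1 with 5 under the same palladium–ligand system gives the spiro adduct F2. Its cis isomer is purified by crystallisation or chromatography.
- Refluxing methanol opens the dioxanedione ring with loss of acetone to give the malonic half-ester F3.
- MeI and K2CO3 in DMF return to the route at 6.

2. Step 7. At 140 °C three processes threaten the step: sigmatropic migration of the prenyl group, heterolysis of the benzylic lactone C–O bond followed by loss of the wrong carboxyl group, and β-elimination of the ring A oxygen from the lactone enolate with scrambling at C7. The fallback replaces halide dealkylation by hydrolysis and neutral decarboxylation.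
- Setting out from 14, Me3SnOH in 1,2-dichloroethane at 80 °C cleaves the methyl ester to the lactone acid F4. Any opened lactone re-closes on mildly acidic work-up.
- F4 loses CO2 through a cyclic enol transition state in toluene at about 100 °C. No free enolate is involved and the temperature is lower.
- Ketonisation again gives only the cis-fused bicycle, so the sequence comes back at 15.

3. Step 9. The acid may remove the prenyl group, the benzylic cation may lose a proton towards C8', or exo selectivity may be incomplete. The fallback fixes C7' first and closes ring B under base.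
- Setting out from 16, MnO2 in CH2Cl2 oxidises only the benzylic carbinol to the keto alcohol F5.
- LiBH(s-Bu)3 in THF at −78 °C delivers hydride anti to C8 (Felkin–Anh model), the stereochemical complement of aryl addition to the aldehyde. This should give the (7'S)-diol F6.
- One equivalent of MsCl with Et3N in CH2Cl2 sulfonylates the primary hydroxyl to the primary mesylate F7.
- The C7' hydroxyl displaces the mesylate (5-exo-tet, retention at C7'), and the sequence comes back at 17.

Further compounds
F1 | step 3 | 5-[(3-methoxy-4-tosyloxyphenyl)methylidene]-2,2-dimethyl-1,3-dioxane-4,6-dione | COc1cc(C=C2C(=O)OC(C)(C)OC2=O)ccc1OS(=O)(=O)c1ccc(C)cc1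
F2 | step 3 | (1S,4R)-8,8-dimethyl-1-(3-methoxy-4-tosyloxyphenyl)-4-vinyl-2,7,9-trioxaspiro[4.5]decane-6,10-dione | COc1cc([C@@H]2OC[C@H](C=C)C23C(=O)OC(C)(C)OC3=O)ccc1OS(=O)(=O)c1ccc(C)cc1
F3 | step 3 | (2S,4R)-3-methoxycarbonyl-2-(3-methoxy-4-tosyloxyphenyl)-4-vinyltetrahydrofuran-3-carboxylic acid (C3 epimers) | COc1cc([C@@H]2OC[C@H](C=C)C2(C(=O)O)C(=O)OC)ccc1OS(=O)(=O)c1ccc(C)cc1
F4 | step 7 | lactone acid, (7S,8S,8'R), CO2H on C8, C7' epimers | COc1cc([C@@H]2OC[C@H]3[C@]2(C(=O)O)C(=O)OC3c2ccc(OCC=C(C)C)c(OC)c2)ccc1OS(=O)(=O)c1ccc(C)cc1
F5 | step 9 | keto alcohol, (7R,8R,8'R), C7' ketone | COc1cc([C@@H]2OC[C@H](C(=O)c3ccc(OCC=C(C)C)c(OC)c3)[C@@H]2CO)ccc1OS(=O)(=O)c1ccc(C)cc1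
F6 | step 9 | diol, single epimer (7R,8R,7'S,8'R) | COc1cc([C@@H]2OC[C@H]([C@H](O)c3ccc(OCC=C(C)C)c(OC)c3)[C@@H]2CO)ccc1OS(=O)(=O)c1ccc(C)cc1
F7 | step 9 | C9 methanesulfonate of F6 | COc1cc([C@@H]2OC[C@H]([C@H](O)c3ccc(OCC=C(C)C)c(OC)c3)[C@@H]2COS(C)(=O)=O)ccc1OS(=O)(=O)c1ccc(C)cc1
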